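**Retrosynthetic overview**
1. Borregomycin E ⇒ double O-methylation of the 5,6-catechol of the indolo[2,3-a]carbazole, which is the aromatic enediol tautomer of a cyclic acyloin.
2. Acyloin ⇒ C5–C6 bond by a carbene-catalysed intramolecular benzoin reaction of 6,6'-dichloro-2,2'-biindole-3,3'-dicarbaldehyde: the Breslow acyl anion of one formyl group attacks the other, normally equally electrophilic, formyl carbon.
3. Dialdehyde ⇒ C2–C2' reductive homocoupling of 2-bromo-6-chloroindole-3-carbaldehyde.
4. Bromo aldehyde ⇒ 6-chlorooxindole by Vilsmeier haloformylation.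
5. Ring order: chlorinated benzo rings bought in place → both pyrrole rings aromatised (step 1) → biaryl bond (step 2) → central benzene ring C closed last (step 3).

Assumption: the target has no stereocentre and is achiral, so the single compound drawn is made and no stereocontrol is needed; the transient acyloin 6 is racemic and its stereocentre disappears on tautomerisation.

**Step 1**
Reactants: 1 6-chlorooxindole (6-chloro-1,3-dihydro-2H-indol-2-one)
Product: 3 2-bromo-6-chloro-1H-indole-3-carbaldehyde, via [(2-bromo-6-chloro-1H-indol-3-yl)methylidene]dimethylammonium bromide 2 (not isolated)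
Conditions: POBr3 (2.5 equiv), DMF (3 equiv), CH2Cl2, 0 °C → reflux; then ice/H2O, aq NaOH to pH 8, rt
Reagents that add atoms: N,N-dimethylformamide CN(C)C=O; phosphorus oxybromide O=P(Br)(Br)Br; water O
Why: Vilsmeier–Haack–Arnold haloformylation, in which the bromo-iminium reagent C-formylates the oxindole enol at C3, the activated lactam oxygen is displaced by bromide with aromatisation to the 2-bromoindole, and water hydrolyses iminium salt 2 to the aldehyde, leaving the aryl C–Cl untouched and creating no stereocentre.

**Step 2**
Reactants: 3 2-bromo-6-chloro-1H-indole-3-carbaldehyde (2 equiv)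
Product: 5 6,6'-dichloro-1H,1'H-2,2'-biindole-3,3'-dicarbaldehyde, via 6-chloro-2-(trimethylstannyl)-1H-indole-3-carbaldehyde 4 (not isolated)
Conditions: Pd(PPh3)4 (5 mol%), Me3SnSnMe3 (0.55 equiv), 1,4-dioxane, Ar, 100 °C
Reagents that add atoms: none
Why: Ditin-mediated reductive homocoupling of Stille–Kelly type, in which zerovalent palladium inserts only into the activated C2–Br bond (α to N, β to the formyl group) and not into the aryl C–Cl, half of 3 is stannylated to 4 and this cross-couples with the remaining 3, with N–H and formyl groups tolerated.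

**Step 3**
Reactants: 5 6,6'-dichloro-1H,1'H-2,2'-biindole-3,3'-dicarbaldehyde
Product: 8 2,9-dichloro-5,6-dimethoxy-11,12-dihydroindolo[2,3-a]carbazole (borregomycin E), via acyloin 2,9-dichloro-6-hydroxy-11,12-dihydroindolo[2,3-a]carbazol-5(6H)-one 6 (not isolated), via catechol 2,9-dichloro-11,12-dihydroindolo[2,3-a]carbazole-5,6-diol 7 (not isolated)
Conditions: 2-mesityl-6,7-dihydro-5H-pyrrolo[2,1-c][1,2,4]triazol-2-ium chloride (15 mol%), DBU (30 mol%), degassed DMF, Ar, 60 °C, to full conversion of 5; then K2CO3 (3 equiv), MeI (2.5 equiv), 0 °C → rt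
Reagents that add atoms: iodomethane CI
Why: Proposed new method: the triazolylidene adds to one formyl group to give a Breslow intermediate (acyl anion equivalent) whose former carbonyl carbon attacks the neighbouring formyl carbon in a six-membered-ring-forming intramolecular benzoin reaction, acyloin 6 tautomerises irreversibly to the aromatic catechol 7 (which pulls the otherwise unfavourable additions to these vinylogous-formamide aldehydes forward), and the phenoxides are then O-methylated under Williamson conditions in preference to the much less acidic carbazole-type N–H; the closest known reactions are the cyanide- or carbene-catalysed cyclisation of biphenyl-2,2'-dicarbaldehyde to phenanthrene-9,10-diol/quinone and the K2CO3/MeI O-methylation of hydroxycarbazoles, and no stereocentre remains.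

**Compound list**
1 | 6-chlorooxindole (6-chloro-1,3-dihydro-2H-indol-2-one) | O=C1Cc2ccc(Cl)cc2N1 | starting material
2 | [(2-bromo-6-chloro-1H-indol-3-yl)methylidene]dimethylammonium bromide | C[N+](C)=Cc1c(Br)[nH]c2cc(Cl)ccc12.[Br-] | intermediate
3 | 2-bromo-6-chloro-1H-indole-3-carbaldehyde | O=Cc1c(Br)[nH]c2cc(Cl)ccc12 | intermediate
4 | 6-chloro-2-(trimethylstannyl)-1H-indole-3-carbaldehyde | C[Sn](C)(C)c1[nH]c2cc(Cl)ccc2c1C=O | intermediate
5 | 6,6'-dichloro-1H,1'H-2,2'-biindole-3,3'-dicarbaldehyde | O=Cc1c(-c2[nH]c3cc(Cl)ccc3c2C=O)[nH]c2cc(Cl)ccc12 | intermediate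
6 | (±)-2,9-dichloro-6-hydroxy-11,12-dihydroindolo[2,3-a]carbazol-5(6H)-one | O=C1C(O)c2c([nH]c3cc(Cl)ccc23)-c2[nH]c3cc(Cl)ccc3c12 | intermediate
7 | 2,9-dichloro-11,12-dihydroindolo[2,3-a]carbazole-5,6-diol | Oc1c(O)c2c3ccc(Cl)cc3[nH]c2c2[nH]c3cc(Cl)ccc3c12 | intermediate
8 | borregomycin E (2,9-dichloro-5,6-dimethoxy-11,12-dihydroindolo[2,3-a]carbazole) | COc1c(OC)c2c3ccc(Cl)cc3[nH]c2c2[nH]c3cc(Cl)ccc3c12 | target

**Totals**
Total step count: 3. Longest linear sequence: 3 steps (1 → 3 → 5 → 8).

**Steps most likely to fail, with fallbacks**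

Step 3 (highest risk). The formyl groups of 5 are vinylogous formamides and weak acceptors. The substrate N–H is more acidic than the azolium salt, so little free carbene is present. Catechol 7 is air-sensitive, and any unreacted 5 would be N-methylated. The fallback sets out from 5 and comes back to the route at 7. The same C5–C6 bond is made by reductive ketyl–ketyl (pinacol) cyclisation with SmI2 (THF/HMPA, −78 °C → rt), which needs no nucleophilic addition to the deactivated carbonyl, giving (±)-trans-2,9-dichloro-5,6,11,12-tetrahydroindolo[2,3-a]carbazole-5,6-diol F1 (any cis isomer serves equally). Dehydrogenation with DDQ (2.2 equiv, dioxane, rt) gives bench-stable 2,9-dichloro-11,12-dihydroindolo[2,3-a]carbazole-5,6-dione F2, which can be purified and stored. Reduction with Na2S2O4 (THF/H2O, Ar) returns catechol 7, which is methylated at once as in the second stage of step 3 (K2CO3, MeI, acetone) to give 8.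

Step 2. With a free N–H and a formyl group, the in-situ stannane 4 may be protodestannylated, or the Stille coupling to the di-ortho-substituted biaryl may stall. The fallback sets out from 3 and comes back at 5. Protection with Boc2O/DMAP (MeCN, rt) gives tert-butyl 2-bromo-6-chloro-3-formyl-1H-indole-1-carboxylate F3. Ullmann-type reductive homocoupling with CuTC, Cu(O2C-C4H3S) (3 equiv, NMP, rt), follows; the ortho formyl and carbamate groups chelate monovalent copper and direct it into the C2–Br bond while the aryl C–Cl stays intact. This gives di-tert-butyl 6,6'-dichloro-3,3'-diformyl-1H,1'H-2,2'-biindole-1,1'-dicarboxylate F4, and TFA/CH2Cl2 (rt) removes both Boc groups to give 5.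

Step 1. The one-pot haloformylation can give mixtures (incomplete oxygen-to-bromine exchange, N-formylation, tar). The fallback sets out from 1 and comes back at 2, separating the two events. Condensation of 1 with DMF dimethyl acetal (toluene, 80 °C) gives crystalline (3E)-6-chloro-3-[(dimethylamino)methylidene]-1,3-dihydro-2H-indol-2-one F5 (E/Z mixture, E drawn; the geometry is lost in the next operation). POBr3 (1.3 equiv, 1,2-dichloroethane, 60 °C) then O-phosphorylates the vinylogous urea and lets bromide displace at C2 with aromatisation to iminium salt 2, which the aqueous work-up of step 1 hydrolyses to 3.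

**Further compounds**
F1 | step 3 | (±)-trans-2,9-dichloro-5,6,11,12-tetrahydroindolo[2,3-a]carbazole-5,6-diol (racemate, one enantiomer drawn) | O[C@H]1[C@H](O)c2c3ccc(Cl)cc3[nH]c2-c2[nH]c3cc(Cl)ccc3c12
F2 | step 3 | 2,9-dichloro-11,12-dihydroindolo[2,3-a]carbazole-5,6-dione | O=C1C(=O)c2c3ccc(Cl)cc3[nH]c2-c2[nH]c3cc(Cl)ccc3c12
F3 | step 2 | tert-butyl 2-bromo-6-chloro-3-formyl-1H-indole-1-carboxylate | CC(C)(C)OC(=O)n1c(Br)c(C=O)c2ccc(Cl)cc12
F4 | step 2 | di-tert-butyl 6,6'-dichloro-3,3'-diformyl-1H,1'H-2,2'-biindole-1,1'-dicarboxylate | CC(C)(C)OC(=O)n1c(-c2c(C=O)c3ccc(Cl)cc3n2C(=O)OC(C)(C)C)c(C=O)c2ccc(Cl)cc12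
F5 | step 1 | (3E)-6-chloro-3-[(dimethylamino)methylidene]-1,3-dihydro-2H-indol-2-one | CN(C)/C=C1/C(=O)Nc2cc(Cl)ccc12
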